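**Plan**

- Retrosynthesis: the three phenols are masked as methyl ethers, and the saturated twelve-carbon bridge (C1 on ring B, C12 on ring A) is traced back to a 3,11-diene. Both alkenes, C3=C4 and C11=C12, are cut at once.
- That cut releases C4–C11, eight contiguous unsubstituted carbons that map onto cis-cyclooctene. What remains is a diaryl ether with only a vinyl group on ring A (C12) and a but-3-enyl group on ring B (C1–C3).
- Further cuts: the ring A–vinyl bond (Suzuki–Miyaura), C1–C2 (allyl Grignard addition to an aldehyde, then benzylic deoxygenation) and the ring A–O bond of the diaryl ether (Chan–Lam).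
- Forward: diaryl ether first, then the butenyl arm, then the vinyl group. The 20-membered ring, the only ring made, closes in the three-component metathesis; hydrogenation and O-demethylation finish the synthesis.
- Stereochemistry: the target has no stereocenter. The racemic carbinol of step 2 is erased in step 3, and the alkene geometry of step 5 is erased in step 6.

Key step: step 5

Remark: the two ring alkenes formed in step 5 are drawn E,E as the expected thermodynamic major isomer; any Z isomers would be carried along, since step 6 saturates both.

**Route**

Step 1
Reactants: 1 syringaldehyde; 2 3-bromo-5-methoxyphenylboronic acid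
Product: 3 4-(3-bromo-5-methoxyphenoxy)-3,5-dimethoxybenzaldehyde
Conditions: 2 (2 equiv), Cu(OAc)2 (2 equiv), pyridine (5 equiv), 4 Å MS, CH2Cl2, dry air, rt
Reagents that add atoms: none
Why: Chan–Lam oxidative etherification, in which transmetalation of the arylboronic acid to divalent copper and C–O reductive elimination proceed at room temperature, tolerate a phenol flanked by two ortho substituents and leave both the aldehyde and the aryl bromide untouched.

Step 2
Reactants: 3 4-(3-bromo-5-methoxyphenoxy)-3,5-dimethoxybenzaldehyde; 4 allylmagnesium bromide
Product: 5 rac-1-[4-(3-bromo-5-methoxyphenoxy)-3,5-dimethoxyphenyl]but-3-en-1-ol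
Conditions: 4 (1.3 equiv), THF, −78 → 0 °C; then aq NH4Cl
Reagents that add atoms: none
Why: Grignard 1,2-addition of the allyl nucleophile to the aldehyde is far faster at low temperature than magnesium–bromine exchange on ring A; the carbinol stereocenter forms as a racemate and is removed in step 3.

Step 3
Reactants: 5 rac-1-[4-(3-bromo-5-methoxyphenoxy)-3,5-dimethoxyphenyl]but-3-en-1-ol
Product: 6 2-(3-bromo-5-methoxyphenoxy)-5-(but-3-en-1-yl)-1,3-dimethoxybenzene
Conditions: Et3SiH (3 equiv), CF3CO2H (5 equiv), CH2Cl2, −20 → 0 °C
Reagents that add atoms: none
Why: Ionic hydrogenation, in which acid ionises the benzylic alcohol to a cation stabilised by the para aryloxy group and triethylsilane traps it by hydride transfer faster than the unactivated terminal alkene or the aryl bromide can react.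

Step 4
Reactants: 6 2-(3-bromo-5-methoxyphenoxy)-5-(but-3-en-1-yl)-1,3-dimethoxybenzene
Product: 7 5-(but-3-en-1-yl)-1,3-dimethoxy-2-(3-methoxy-5-vinylphenoxy)benzene
Conditions: vinylboronic acid pinacol ester (1.5 equiv), Pd(PPh3)4 (5 mol%), K2CO3 (3 equiv), 1,4-dioxane/H2O 4:1, 90 °C
Reagents that add atoms: vinylboronic acid pinacol ester (4,4,5,5-tetramethyl-2-vinyl-1,3,2-dioxaborolane), C=CB1OC(C)(C)C(C)(C)O1
Why: Suzuki–Miyaura coupling, in which oxidative addition of zerovalent palladium into the only C–Br bond and transmetalation with the vinylboronate outpace any Heck reaction at the remote terminal alkene; the vinyl group is introduced only now because it would not survive step 3.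

Step 5
Reactants: 7 5-(but-3-en-1-yl)-1,3-dimethoxy-2-(3-methoxy-5-vinylphenoxy)benzene; 8 cis-cyclooctene
Product: 10 (3E,11E)-20-membered macrocyclic diene trimethyl ether (ring B–CH2CH2–CH=CH–(CH2)6–CH=CH–ring A), via open-chain triene 9 (not isolated)
Conditions: second-generation Grubbs catalyst RuCl2(=CHPh)(H2IMes)(PCy3) (10 mol% in two portions), 1,4-benzoquinone (20 mol%), toluene (1 mM in 7), 60 °C, Ar sparge, 8 (1.5 equiv) by syringe pump over 10 h, then 12 h further; ethyl vinyl ether quench
Reagents that add atoms: none
Why: Proposed new method: a ruthenium alkylidene loaded on the butenyl terminus of 7 should open strained cis-cyclooctene 8 by [2+2]/retro-[2+2], forming C3=C4 and the open-chain triene 9 (or its chain-end ruthenium alkylidene), and ring-closing metathesis of that C11 terminus onto the ring A vinyl group then forms C11=C12 and expels ethylene. The closest known reaction type is the ring-expansion metathesis of acyclic bis-acrylate-type dienes with cycloalkenes, supported by ring-opening cross-metathesis of cyclooctene with terminal alkenes and by macrocyclic ring-closing metathesis, but a one-unit insertion into a diene made of a styrene and an unactivated terminal alkene has no direct precedent. The single ring is closed as a 20-membered ring by ring-closing metathesis at C11=C12 (or at C3=C4 if the vinyl arm is engaged first) under high dilution, and no stereocenter is formed; the alkene geometry does not matter because step 6 saturates both double bonds. The selectivity needed is insertion of exactly one C8 unit without direct closure or dimerisation of 7: direct closure would give a 12-membered ring strained by the para-bridged ring B, slow addition keeps free cyclooctene below the effective molarity of the 20-membered closure, and high dilution disfavours intermolecular coupling of 7. Because every metathesis event is reversible with this catalyst while ethylene is swept out, over-inserted oligomers should back-bite to the unstrained 20-membered ring, the small excess of 8 should be left as separable hydrocarbon rings, and 1,4-benzoquinone is included to suppress alkene migration by ruthenium hydrides that would shorten the bridge.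

Step 6
Reactants: 10 (3E,11E)-20-membered macrocyclic diene trimethyl ether
Product: 11 saturated 20-membered macrocycle trimethyl ether (ring B–(CH2)12–ring A)
Conditions: H2 (1 atm), 10% Pd/C, EtOAc, rt
Reagents that add atoms: none
Why: Heterogeneous catalytic hydrogenation saturates both disubstituted ring alkenes whatever their geometry, while the aryl methyl ethers and the diaryl ether are inert under these conditions.

Step 7
Reactants: 11 saturated 20-membered macrocycle trimethyl ether
Product: 12 CNP0314249.0 (macrocyclic triol)
Conditions: BBr3 (6 equiv), CH2Cl2, −78 °C → rt; then ice-water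
Reagents that add atoms: none
Why: Lewis acid ether cleavage, in which BBr3 coordinates each methoxy oxygen and bromide removes the methyl group by SN2, whereas the diaryl ether offers no alkyl carbon for attack and survives.

**Compound list**

1 | syringaldehyde (4-hydroxy-3,5-dimethoxybenzaldehyde) | COc1cc(C=O)cc(OC)c1O | starting material
2 | 3-bromo-5-methoxyphenylboronic acid | COc1cc(Br)cc(B(O)O)c1 | starting material
3 | 4-(3-bromo-5-methoxyphenoxy)-3,5-dimethoxybenzaldehyde | COc1cc(Br)cc(Oc2c(OC)cc(C=O)cc2OC)c1 | intermediate
4 | allylmagnesium bromide | C=CC[Mg]Br | starting material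
5 | rac-1-[4-(3-bromo-5-methoxyphenoxy)-3,5-dimethoxyphenyl]but-3-en-1-ol | COc1cc(Br)cc(Oc2c(OC)cc(C(O)CC=C)cc2OC)c1 | intermediate
6 | 2-(3-bromo-5-methoxyphenoxy)-5-(but-3-en-1-yl)-1,3-dimethoxybenzene | COc1cc(Br)cc(Oc2c(OC)cc(CCC=C)cc2OC)c1 | intermediate
7 | 5-(but-3-en-1-yl)-1,3-dimethoxy-2-(3-methoxy-5-vinylphenoxy)benzene | COc1cc(C=C)cc(Oc2c(OC)cc(CCC=C)cc2OC)c1 | intermediate
8 | cis-cyclooctene | C1CC/C=C\CCC1 | starting material
9 | 5-[(3E)-dodeca-3,11-dien-1-yl]-1,3-dimethoxy-2-(3-methoxy-5-vinylphenoxy)benzene (open-chain triene, not isolated) | COc1cc(C=C)cc(Oc2c(OC)cc(CC/C=C/CCCCCCC=C)cc2OC)c1 | intermediate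
10 | (3E,11E)-20-membered macrocyclic diene trimethyl ether: ring A (5-methoxy-1,3-phenylene) and ring B (2,6-dimethoxy-1,4-phenylene) joined by the ether oxygen and by the bridge ring B–CH2CH2–CH=CH–(CH2)6–CH=CH–ring A | COc1cc(/C=C/CCCCCC/C=C/CC2)cc(c1)Oc1c(OC)cc2cc1OC | intermediate
11 | saturated 20-membered macrocycle trimethyl ether: the same rings joined by the ether oxygen and a (CH2)12 bridge | COc1cc2cc(c1)Oc1c(OC)cc(cc1OC)CCCCCCCCCCCC2 | intermediate
12 | CNP0314249.0: ring A (5-hydroxy-1,3-phenylene) and ring B (2,6-dihydroxy-1,4-phenylene) joined by the ether oxygen and a (CH2)12 bridge | Oc1cc2cc(c1)Oc1c(O)cc(cc1O)CCCCCCCCCCCC2 | target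

**Count**

Total steps: 7. Longest linear sequence: 7 steps (from 1 to 12).

**Steps most likely to fail**

Step 5 (proposed new method). Insertion of two or more cyclooctene units, or of none (cyclodimerisation of 7), may persist if secondary metathesis at the styrenyl alkene is too slow to equilibrate the mixture, and alkene migration before metathesis would delete a bridge carbon. The fallback uses known chemistry only and sets out from bromide 6. 1,9-Decadiene (excess) is hydroborated with 9-borabicyclo[3.3.1]nonane to B-(dec-9-en-1-yl)-9-borabicyclo[3.3.1]nonane F1. Once the hydroboration is complete, so that the butenyl group of 6 is never exposed to free borane, F1 is coupled with 6 in a B-alkyl Suzuki–Miyaura reaction (PdCl2(dppf), dppf = 1,1'-bis(diphenylphosphino)ferrocene, K3PO4, THF/DMF/H2O, 60 °C). This should give 5-(but-3-en-1-yl)-2-[3-(dec-9-en-1-yl)-5-methoxyphenoxy]-1,3-dimethoxybenzene F2. Ordinary macrocyclic ring-closing metathesis of F2 (second-generation Grubbs catalyst, CH2Cl2, 1 mM, 40 °C) then closes the same 20-membered ring at C3=C4 alone, giving the 20-membered macrocyclic monoene trimethyl ether F3. Hydrogenation of F3 (H2, Pd/C, EtOAc) returns to the route at 11.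

Step 1. The doubly ortho-substituted, aldehyde-deactivated phenoxide of 1 may transfer to copper too slowly, so that protodeboronation and oxidative homocoupling of 2 consume the aryl donor. In the fallback, 1 is coupled as the nucleophile with commercial 1-bromo-3-iodo-5-methoxybenzene in an Ullmann-type etherification (CuI, picolinic acid, K3PO4, DMSO, 90 °C). This should engage only the C–I bond. It sets out from 1, returns directly at 3, and makes no compound outside the list (F0).

Step 3. Ionisation of the carbinol may be diverted. Proton loss from the benzylic cation toward the conjugated diene, followed by reprotonation and reduction, would move the double bond inward, and the electron-rich ring A of a second molecule may capture the cation. The fallback sets out from aldehyde 3. NaBH4 reduction (MeOH, 0 °C) should give [4-(3-bromo-5-methoxyphenoxy)-3,5-dimethoxyphenyl]methanol F4. PBr3 (CH2Cl2, 0 °C) should convert it into 5-(bromomethyl)-2-(3-bromo-5-methoxyphenoxy)-1,3-dimethoxybenzene F5. Displacement of the benzylic bromide with allylmagnesium bromide 4 (THF, 0 °C) forms the same C1–C2 bond without any cation and returns to the route at 6.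

**Further compounds**

F1 | step 5 | B-(dec-9-en-1-yl)-9-borabicyclo[3.3.1]nonane | C=CCCCCCCCCB1C2CCCC1CCC2
F2 | step 5 | 5-(but-3-en-1-yl)-2-[3-(dec-9-en-1-yl)-5-methoxyphenoxy]-1,3-dimethoxybenzene | COc1cc(CCCCCCCCC=C)cc(Oc2c(OC)cc(CCC=C)cc2OC)c1
F3 | step 5 | 20-membered macrocyclic monoene trimethyl ether (ring B–CH2CH2–CH=CH–(CH2)8–ring A, E drawn) | COc1cc2cc(c1)Oc1c(OC)cc(cc1OC)CC/C=C/CCCCCCCC2
F0 | step 1 | none | none
F4 | step 3 | [4-(3-bromo-5-methoxyphenoxy)-3,5-dimethoxyphenyl]methanol | COc1cc(Br)cc(Oc2c(OC)cc(CO)cc2OC)c1
F5 | step 3 | 5-(bromomethyl)-2-(3-bromo-5-methoxyphenoxy)-1,3-dimethoxybenzene | COc1cc(Br)cc(Oc2c(OC)cc(CBr)cc2OC)c1
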